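Ring C is cut at C2–C3 and C4–C4a. C2 is an aldehyde-level carbon held between O1 and the 3,4-dimethoxyphenyl group, and C4 is a carboxyl-level carbon on the strongly nucleophilic C4a of ring A; the pyranone therefore maps onto a stepwise [4+2] union of an aryloxy-stabilised carbenium ion (C4a–C8a–O1–C2) with 1,1-dimethoxyethene (C3–C4). In one operation a confined chiral Brønsted acid ionises a racemic acetoxy acetal, its anion steers the ketene acetal to one face of C2, and the new dimethoxycarbenium ion closes ring C on C4a, creating two C–C bonds and the S stereocentre. The precursor is the mixed acetal of 3,4-dimethoxybenzaldehyde with 2,3,5-trimethoxyphenol and acetic acid.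

Key step: step 6

Remark: C2 of the target is S by the CIP rules. Which enantiomer of the chiral acid delivers 2S cannot be predicted with certainty, so the route assumes the catalyst hand is assigned by trial.

Step 1
Reactants: 1 3-bromo-4,5-dimethoxybenzaldehyde
Product: 3 3-bromo-4,5-dimethoxyphenol, via 3-bromo-4,5-dimethoxyphenyl formate 2 (not isolated)
Conditions: mCPBA (1.3 equiv), CH2Cl2, 0 °C to rt; aq. Na2S2O3/NaHCO3 wash; crude formate, K2CO3 (cat.), MeOH, rt
Reagents that add atoms: mCPBA, OOC(=O)c1cccc(Cl)c1
Why: Baeyer–Villiger oxidation (Dakin-type), in which the aryl group para to a methoxy donor migrates in preference to hydride, followed by base-catalysed methanolysis of the aryl formate.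

Step 2
Reactants: 3 3-bromo-4,5-dimethoxyphenol
Product: 4 1-bromo-2,3,5-trimethoxybenzene
Conditions: MeI, K2CO3, acetone, reflux
Reagents that add atoms: iodomethane, CI
Why: Williamson ether synthesis; the potassium phenoxide is the only nucleophile and is methylated by SN2 attack on iodomethane.

Step 3
Reactants: 4 1-bromo-2,3,5-trimethoxybenzene
Product: 5 2,3,5-trimethoxyphenol
Conditions: Pd2(dba)3 (2 mol %), t-BuXPhos (8 mol %), KOH (3 equiv), 1,4-dioxane/H2O, 100 °C; then aq. HCl
Reagents that add atoms: potassium hydroxide, [K+].[OH-]
Why: Buchwald–Hartwig-type C–O coupling of an aryl bromide with hydroxide; the bulky biaryl phosphine allows reductive elimination from an electron-rich, ortho-substituted aryl palladium hydroxide, and excess aqueous hydroxide suppresses diaryl ether formation.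

Step 4
Reactants: 5 2,3,5-trimethoxyphenol; 6 3,4-dimethoxybenzoyl chloride
Product: 7 2,3,5-trimethoxyphenyl 3,4-dimethoxybenzoate
Conditions: Et3N, DMAP (cat.), CH2Cl2, 0 °C to rt
Reagents that add atoms: none
Why: Nucleophilic acyl substitution (DMAP-catalysed O-acylation of a phenol by an acid chloride), which should be fast even for the ortho-methoxy phenol.

Step 5
Reactants: 7 2,3,5-trimethoxyphenyl 3,4-dimethoxybenzoate
Product: 9 acetoxy(3,4-dimethoxyphenyl)methyl 2,3,5-trimethoxyphenyl ether (racemic), via diisobutylaluminium hemiacetal 8 (not isolated)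
Conditions: i-Bu2AlH (1.2 equiv), CH2Cl2, −78 °C; then pyridine, DMAP, Ac2O, −78 °C to 0 °C; aq. NH4Cl/potassium sodium tartrate; Et3N-buffered chromatography or use crude
Reagents that add atoms: acetic anhydride, CC(=O)OC(C)=O
Why: Reductive acetylation of an ester: one hydride adds at −78 °C, the tetrahedral aluminium alkoxide 8 is held by chelation to the neighbouring methoxy oxygen and is O-acetylated in situ before it can collapse to the aldehyde; the acetal carbon forms as a racemate, which is harmless because it becomes planar in step 6.

Step 6
Reactants: 9 acetoxy(3,4-dimethoxyphenyl)methyl 2,3,5-trimethoxyphenyl ether (racemic); 10 1,1-dimethoxyethene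
Product: 13 (S)-2-(3,4-dimethoxyphenyl)-4,4,5,7,8-pentamethoxychroman, via O-aryl oxocarbenium ion 11 (not isolated), via open-chain dimethoxycarbenium ion 12 (not isolated)
Conditions: chiral IDPi Brønsted acid (N-triflyl imidodiphosphorimidate on 3,3′-diaryl-BINOL units, 5 mol %), 10 (3 equiv, added slowly over several hours), toluene/CH2Cl2, −78 °C, strictly anhydrous; Et3N quench at −78 °C
Reagents that add atoms: none
Why: Proposed new method: the acid, or the dimethoxycarbenium ion it forms with 10, removes acetate from racemic 9 to give the planar cation 11 paired with the chiral IDPi anion; 10 adds to C2 (bond C2–C3) and cation 12 then alkylates the free ortho carbon of the aryloxy ring (bond C4–C4a), loss of the ring proton restoring the arene and the acid, while the acetic acid released is consumed by a second equivalent of 10 as methyl acetate. The nearest known reactions are the SnCl4-promoted oxa-Povarov annulation of O-aryl oxocarbenium ions with alkenes, which gives racemic chromans, and IDPi-controlled Mukaiyama additions of silyl ketene acetals to oxocarbenium ions generated from acetates; new here is their combination with a simple ketene acetal whose adduct cation is captured by the arene. Ring C closes by intramolecular Friedel–Crafts alkylation, 6-endo with respect to the arene, so the process is a stepwise cationic [4+2] annulation and not a concerted cycloaddition. C2 is the only new stereocentre and is set in the first C–C bond formation: both enantiomers of 9 converge on 11, and the confined anion must leave the Si face of C2 open for 10, which gives 2S. Three selectivities are needed: acetate and not the aryloxide must depart, which the much better nucleofugality of acetate and the stability of the aryl-conjugated O-aryl cation secure; ring closure must go to one carbon, and only one ortho position is free, activated ortho by O1 and the 5-methoxy group and para by the 7-methoxy group (chroman numbering); and cyclisation must outrun methyl loss to the open-chain ester and oligomerisation of 10, for which the non-nucleophilic anion, the low temperature and the slow addition of 10 are chosen.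

Step 7
Reactants: 13 (S)-2-(3,4-dimethoxyphenyl)-4,4,5,7,8-pentamethoxychroman
Product: 14 (2S)-2-(3,4-dimethoxyphenyl)-5,7,8-trimethoxychroman-4-one (CNP0306872.1)
Conditions: PPTS (10 mol %), acetone/H2O, rt (crude 13 may be used directly)
Reagents that add atoms: water, O
Why: Acid-catalysed hydrolysis of a dimethyl ketal (any 4-methoxy-2H-chromene formed by loss of methanol converges on the same ketone); the weak acid at room temperature should neither open ring C by retro-oxa-Michael reaction nor ionise the C2–O1 bond, so C2 stays S.

Compound list
1 | 3-bromo-4,5-dimethoxybenzaldehyde | COc1cc(C=O)cc(Br)c1OC | starting material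
2 | 3-bromo-4,5-dimethoxyphenyl formate | COc1cc(OC=O)cc(Br)c1OC | intermediate (not isolated)
3 | 3-bromo-4,5-dimethoxyphenol | COc1cc(O)cc(Br)c1OC | intermediate
4 | 1-bromo-2,3,5-trimethoxybenzene | COc1cc(OC)cc(Br)c1OC | intermediate
5 | 2,3,5-trimethoxyphenol | COc1cc(OC)cc(O)c1OC | intermediate
6 | 3,4-dimethoxybenzoyl chloride | COc1ccc(C(=O)Cl)cc1OC | starting material
7 | 2,3,5-trimethoxyphenyl 3,4-dimethoxybenzoate | COc1ccc(C(=O)Oc2cc(OC)cc(OC)c2OC)cc1OC | intermediate
8 | diisobutylaluminium hemiacetal of 7, [(3,4-dimethoxyphenyl)(2,3,5-trimethoxyphenoxy)methoxy]diisobutylaluminium (racemic) | COc1ccc(C(O[Al](CC(C)C)CC(C)C)Oc2cc(OC)cc(OC)c2OC)cc1OC | intermediate (not isolated)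
9 | acetoxy(3,4-dimethoxyphenyl)methyl 2,3,5-trimethoxyphenyl ether (racemic) | CC(=O)OC(Oc1cc(OC)cc(OC)c1OC)c1ccc(OC)c(OC)c1 | intermediate
10 | 1,1-dimethoxyethene | C=C(OC)OC | starting material
11 | (3,4-dimethoxybenzylidene)(2,3,5-trimethoxyphenyl)oxonium ion, paired with the IDPi anion | COc1ccc(C=[O+]c2cc(OC)cc(OC)c2OC)cc1OC | intermediate (not isolated)
12 | (S)-3-(3,4-dimethoxyphenyl)-1,1-dimethoxy-3-(2,3,5-trimethoxyphenoxy)propan-1-ylium ion, paired with the IDPi anion | COc1ccc([C@H](CC(OC)=[O+]C)Oc2cc(OC)cc(OC)c2OC)cc1OC | intermediate (not isolated)
13 | (S)-2-(3,4-dimethoxyphenyl)-4,4,5,7,8-pentamethoxychroman | COc1ccc([C@@H]2CC(OC)(OC)c3c(OC)cc(OC)c(OC)c3O2)cc1OC | intermediate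
14 | (2S)-2-(3,4-dimethoxyphenyl)-5,7,8-trimethoxychroman-4-one | COc1ccc([C@@H]2CC(=O)c3c(OC)cc(OC)c(OC)c3O2)cc1OC | target

Total step count: 7
Longest linear sequence: 7 steps (1 to 14); 6 and 10 are used as purchased.

Steps most likely to fail

Step 6. The adduct cation may lose a methyl group to give the open-chain ester, or 10 may oligomerise under the acid, before the arene closes the ring; facial selectivity in the first addition may also be poor. The fallback uses known chemistry, sets out from phenol 5 and comes back at target 14. Ortho-acetylation of 5 (AcOH, BF3·OEt2, 80 °C, a Friedel–Crafts/Fries-type acylation directed to the position next to the hydroxyl by boron chelation) should give 1-(2-hydroxy-3,4,6-trimethoxyphenyl)ethanone F1. Condensation with DMF dimethyl acetal (toluene, 100 °C) should give (E)-3-(dimethylamino)-1-(2-hydroxy-3,4,6-trimethoxyphenyl)prop-2-en-1-one F2, which on treatment with aq. HCl in CH2Cl2 should cyclise to 5,7,8-trimethoxy-4H-chromen-4-one F3. Asymmetric conjugate addition of 3,4-dimethoxyphenylboronic acid to F3, catalysed by Pd(OCOCF3)2 and a t-BuPyOX ligand of the hand that gives 2S (NH4PF6, H2O, ClCH2CH2Cl, 60 °C), should then give 14 directly.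

Step 5. The aryloxy aluminium hemiacetal may collapse to the aldehyde before it is acetylated, leading to over-reduction and loss of the phenol. The fallback sets out from phenol 5 and comes back at acetoxy acetal 9, bypassing ester 7. Addition of acetyl chloride to 3,4-dimethoxybenzaldehyde (ZnCl2 cat., CH2Cl2, 0 °C) should give chloro(3,4-dimethoxyphenyl)methyl acetate F4. O-Alkylation of the caesium phenoxide of 5 with F4 (Cs2CO3, MeCN, 0 °C), an acyloxyalkylation of a phenol, should give 9.

Step 3. Reductive elimination to the phenol may stall on the electron-rich, ortho-substituted aryl palladium species, or the product phenoxide may couple with unreacted bromide. The fallback sets out from bromide 4 and comes back at phenol 5 without palladium. Bromine–lithium exchange (n-BuLi, THF, −78 °C) should give (2,3,5-trimethoxyphenyl)lithium F5. Quenching with B(OMe)3 should give dimethyl (2,3,5-trimethoxyphenyl)boronate F6, and oxidation in the same flask (NaOH, H2O2, 0 °C) should give 5.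

Further compounds
F1 | step 6 | 1-(2-hydroxy-3,4,6-trimethoxyphenyl)ethanone | CC(=O)c1c(O)c(OC)c(OC)cc1OC
F2 | step 6 | (E)-3-(dimethylamino)-1-(2-hydroxy-3,4,6-trimethoxyphenyl)prop-2-en-1-one | CN(C)/C=C/C(=O)c1c(O)c(OC)c(OC)cc1OC
F3 | step 6 | 5,7,8-trimethoxy-4H-chromen-4-one | O=c1ccoc2c(OC)c(OC)cc(OC)c12
F4 | step 5 | chloro(3,4-dimethoxyphenyl)methyl acetate (racemic) | CC(=O)OC(Cl)c1ccc(OC)c(OC)c1
F5 | step 3 | (2,3,5-trimethoxyphenyl)lithium | [Li]c1cc(OC)cc(OC)c1OC
F6 | step 3 | dimethyl (2,3,5-trimethoxyphenyl)boronate | COB(OC)c1cc(OC)cc(OC)c1OC
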